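## Retrosynthetic overview
1. Lappaol A comes from debenzylation and CO2H→CH2OH reduction of an α-benzylated lactone acid. The α-vanillyl arm is cut off as O-benzylvanillyl bromide (trans-selective lactone enolate alkylation).
2. Key cut: the lactone Cα–Cβ bond and the dihydrobenzofuran C2–C3 bond are broken together. This leads back to one acyclic bis(diazo) ester, closed by a double enantioselective Rh-carbene C–H insertion in one flask.
3. Ring order: the three benzene rings are bought. The γ-butyrolactone closes first (Rh carboxamidate, 40 °C) and the dihydrofuran ring second (Rh carboxylate, −60 °C), in the same operation.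
4. The bis(diazo) ester comes from an aryl iodide plus ethyl diazoacetate (Pd), and from a primary alcohol plus bromoacetyl bromide/ditosylhydrazine.
5. The aryl iodide comes from dihydroconiferyl alcohol by ortho-iodination and O-alkylation with the same vanillyl bromide, which is therefore used twice.

Assumption: the catalyst antipodes are named by analogy with the sense of induction of close analogues. Both antipodes of each catalyst are accessible, and the one that gives the drawn configuration is meant.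

## Route

Step 1
Reactants: 1 4-(benzyloxy)-3-methoxybenzyl alcohol
Product: 2 4-(benzyloxy)-3-methoxybenzyl bromide
Conditions: PBr3 (0.4 equiv), Et2O, 0 °C, 1 h; used crude
Reagents that add atoms: phosphorus tribromide, BrP(Br)Br
Why: PBr3 bromination (SN2 on the phosphite ester of an activated benzylic alcohol); no stereocentre is involved.

Step 2
Reactants: 3 dihydroconiferyl alcohol [3-(4-hydroxy-3-methoxyphenyl)propan-1-ol]
Product: 4 3-(4-hydroxy-3-iodo-5-methoxyphenyl)propan-1-ol
Conditions: I2 (1.0 equiv), K2CO3, THF/H2O, 0 °C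
Reagents that add atoms: iodine, II
Why: Electrophilic aromatic iodination of the phenoxide, in which O– directs to its only free ortho position because para is blocked, and the basic medium avoids attack para to OMe.

Step 3
Reactants: 4 3-(4-hydroxy-3-iodo-5-methoxyphenyl)propan-1-ol; 2 4-(benzyloxy)-3-methoxybenzyl bromide
Product: 5 3-{4-[(4-benzyloxy-3-methoxybenzyl)oxy]-3-iodo-5-methoxyphenyl}propan-1-ol
Conditions: K2CO3 (1.5 equiv), DMF, rt
Reagents that add atoms: none
Why: Williamson ether synthesis, where K2CO3 ionises only the phenol so the primary alcohol stays free.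

Step 4
Reactants: 5 iodoaryl benzyl ether alcohol
Product: 6 ethyl 2-{2-[(4-benzyloxy-3-methoxybenzyl)oxy]-5-(3-hydroxypropyl)-3-methoxyphenyl}-2-diazoacetate
Conditions: ethyl diazoacetate (1.5 equiv), Pd(PPh3)4 (5 mol %), Ag2CO3 (0.5 equiv), Et3N, toluene, rt
Reagents that add atoms: ethyl diazoacetate, CCOC(=O)C=[N+]=[N-]
Why: Pd(0)-catalysed cross-coupling of an aryl iodide with the C–H of a diazoacetate (oxidative addition, Ag/base-assisted palladation of the diazo carbon, reductive elimination), which at rt outruns N2 loss so the diazo group is kept.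

Step 5
Reactants: 6 aryl diazoacetate alcohol
Product: 8 bis(diazo) ester, via bromoacetate 7 (not isolated)
Conditions: BrCH2COBr (1.2 equiv), NaHCO3, MeCN, 0 °C, 15 min; then TsNHNHTs (2 equiv), DBU (5 equiv), 0 °C, 30 min, same flask
Reagents that add atoms: bromoacetyl bromide, BrCC(Br)=O; N,N'-ditosylhydrazine, Cc1ccc(cc1)S(=O)(=O)NNS(=O)(=O)c1ccc(C)cc1
Why: O-acylation, then N-alkylation of ditosylhydrazine and double sulfinate elimination (bromoacetate-to-diazoacetate synthesis), under buffered or basic conditions that leave the aryl diazoester untouched.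

Step 6
Reactants: 8 bis(diazo) ester
Product: 10 cis-(2S,3R)-dihydrobenzofuran ethyl ester carrying the (R)-lactone, via lactone aryl diazoester 9 (not isolated)
Conditions: 8 added over 10 h to Rh2(4R-MPPIM)4 (2 mol %), CH2Cl2, reflux; then toluene (3 vol), −60 °C, Rh2(R-PTTL)4 (2 mol %), −60 → −20 °C, same flask, one work-up
Reagents that add atoms: none
Why: Proposed new method: relay double Rh-carbene C–H insertion in one flask – at 40 °C the weakly electrophilic carboxamidate catalyst is attacked only by the unhindered, more nucleophilic CH=N2 carbon, and its carbene inserts 1,5 into one enantiotopic homobenzylic C–H (the catalyst pocket sets the lactone centre R); the fully substituted aryl diazoester survives until the strongly electrophilic carboxylate catalyst is added at −60 °C, where the carboxamidate is dormant and the donor/acceptor carbene inserts 1,5 into the O-activated benzylic C–H (concerted, catalyst-controlled, C2 set S, 2,3-cis ester); the closest known reaction types are the carboxamidate-catalysed enantioselective γ-lactone synthesis from 3-arylpropyl diazoacetates and the N-phthaloyl-tert-leucinate-catalysed synthesis of cis-2-aryl-2,3-dihydrobenzofuran-3-carboxylates from 2-(benzyloxy)aryl diazoacetates, each established alone but not run together on one bis(diazo) substrate.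

Step 7
Reactants: 10 cis ester lactone
Product: 13 trans-(2S,3S)-dihydrobenzofuran-3-carboxylic acid (R)-lactone, via trans ethyl ester 11 (not isolated), via seco hydroxy diacid 12 (not isolated)
Conditions: NaOEt (0.3 equiv), EtOH, rt, 2 h; then 2 M NaOH, rt; then 2 M HCl to pH 1, rt, 2 h
Reagents that add atoms: sodium hydroxide, [Na+].[OH-]
Why: Enolate epimerisation of the arylacetic ester centre C3 to the thermodynamic 2,3-trans isomer, then saponification and acid relactonisation of the γ-hydroxy acid, with C2 and the lactone β-centre non-acidic and therefore unchanged.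

Step 8
Reactants: 13 trans acid lactone; 2 4-(benzyloxy)-3-methoxybenzyl bromide
Product: 15 α-benzylated (3R,4R)-lactone acid, via dilithio carboxylate enolate 14 (not isolated)
Conditions: LiHMDS (2.2 equiv), THF, −78 °C; then 2 (1.1 equiv), −78 → −30 °C; then 1 M HCl
Reagents that add atoms: none
Why: Dianion (carboxylate/lactone enolate) alkylation, in which the carboxylate shields C3–H from deprotonation and the bromide attacks the enolate face anti to the β-substituent, setting Cα as R (trans).

Step 9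
Reactants: 15 α-benzylated lactone acid
Product: 16 di-O-benzyl lappaol A
Conditions: BH3·THF (2 equiv), THF, 0 °C → rt; then H2O
Reagents that add atoms: none
Why: Chemoselective borane reduction of the carboxylic acid via its acyloxyborane, which is far faster than attack on the hindered lactone; no stereocentre is touched, and the C3 descriptor changes from S to R only through CIP priorities.

Step 10
Reactants: 16 di-O-benzyl lappaol A
Product: 17 lappaol A
Conditions: H2 (1 atm), 10 % Pd/C, EtOAc/EtOH, rt, stopped after 2 equiv H2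
Reagents that add atoms: none
Why: Catalytic hydrogenolysis of the two unhindered aryl benzyl ethers, which is faster than cleavage of the ring C2–O bond and leaves all four stereocentres untouched.

## Compound list
1 | 4-(benzyloxy)-3-methoxybenzyl alcohol | COc1cc(CO)ccc1OCc1ccccc1 | starting material
2 | 4-(benzyloxy)-3-methoxybenzyl bromide | COc1cc(CBr)ccc1OCc1ccccc1 | intermediate
3 | 3-(4-hydroxy-3-methoxyphenyl)propan-1-ol (dihydroconiferyl alcohol) | COc1cc(CCCO)ccc1O | starting material
4 | 3-(4-hydroxy-3-iodo-5-methoxyphenyl)propan-1-ol | COc1cc(CCCO)cc(I)c1O | intermediate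
5 | 3-{4-[(4-benzyloxy-3-methoxybenzyl)oxy]-3-iodo-5-methoxyphenyl}propan-1-ol | COc1cc(CCCO)cc(I)c1OCc1ccc(OCc2ccccc2)c(OC)c1 | intermediate
6 | ethyl 2-{2-[(4-benzyloxy-3-methoxybenzyl)oxy]-5-(3-hydroxypropyl)-3-methoxyphenyl}-2-diazoacetate | CCOC(=O)C(=[N+]=[N-])c1cc(CCCO)cc(OC)c1OCc1ccc(OCc2ccccc2)c(OC)c1 | intermediate
7 | ethyl 2-{2-[(4-benzyloxy-3-methoxybenzyl)oxy]-5-[3-(2-bromoacetoxy)propyl]-3-methoxyphenyl}-2-diazoacetate | CCOC(=O)C(=[N+]=[N-])c1cc(CCCOC(=O)CBr)cc(OC)c1OCc1ccc(OCc2ccccc2)c(OC)c1 | intermediate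
8 | ethyl 2-{2-[(4-benzyloxy-3-methoxybenzyl)oxy]-5-[3-(2-diazoacetoxy)propyl]-3-methoxyphenyl}-2-diazoacetate | CCOC(=O)C(=[N+]=[N-])c1cc(CCCOC(=O)C=[N+]=[N-])cc(OC)c1OCc1ccc(OCc2ccccc2)c(OC)c1 | intermediate
9 | ethyl 2-{2-[(4-benzyloxy-3-methoxybenzyl)oxy]-3-methoxy-5-{[(3R)-5-oxooxolan-3-yl]methyl}phenyl}-2-diazoacetate | CCOC(=O)C(=[N+]=[N-])c1cc(C[C@H]2COC(=O)C2)cc(OC)c1OCc1ccc(OCc2ccccc2)c(OC)c1 | intermediate
10 | ethyl (2S,3R)-2-[4-(benzyloxy)-3-methoxyphenyl]-7-methoxy-5-{[(3R)-5-oxooxolan-3-yl]methyl}-2,3-dihydro-1-benzofuran-3-carboxylate (2,3-cis) | O=C1C[C@@H](Cc2cc(OC)c3c(c2)[C@@H](C(=O)OCC)[C@@H](c2ccc(OCc4ccccc4)c(OC)c2)O3)CO1 | intermediate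
11 | ethyl (2S,3S)-2-[4-(benzyloxy)-3-methoxyphenyl]-7-methoxy-5-{[(3R)-5-oxooxolan-3-yl]methyl}-2,3-dihydro-1-benzofuran-3-carboxylate (2,3-trans) | O=C1C[C@@H](Cc2cc(OC)c3c(c2)[C@H](C(=O)OCC)[C@@H](c2ccc(OCc4ccccc4)c(OC)c2)O3)CO1 | intermediate
12 | (2S,3S)-2-[4-(benzyloxy)-3-methoxyphenyl]-5-[(2R)-3-carboxy-2-(hydroxymethyl)propyl]-7-methoxy-2,3-dihydro-1-benzofuran-3-carboxylic acid (disodium salt in the flask, drawn as free acid) | OC(=O)C[C@@H](Cc1cc(OC)c2c(c1)[C@H](C(O)=O)[C@@H](c1ccc(OCc3ccccc3)c(OC)c1)O2)CO | intermediate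
13 | (2S,3S)-2-[4-(benzyloxy)-3-methoxyphenyl]-7-methoxy-5-{[(3R)-5-oxooxolan-3-yl]methyl}-2,3-dihydro-1-benzofuran-3-carboxylic acid | O=C1C[C@@H](Cc2cc(OC)c3c(c2)[C@H](C(O)=O)[C@@H](c2ccc(OCc4ccccc4)c(OC)c2)O3)CO1 | intermediate
14 | dilithium carboxylate/lactone enolate of 13 | [Li+].[Li+].[O-]C1=C[C@@H](Cc2cc(OC)c3c(c2)[C@H](C([O-])=O)[C@@H](c2ccc(OCc4ccccc4)c(OC)c2)O3)CO1 | intermediate
15 | (2S,3S)-2-[4-(benzyloxy)-3-methoxyphenyl]-5-{[(3R,4R)-4-[4-(benzyloxy)-3-methoxybenzyl]-5-oxooxolan-3-yl]methyl}-7-methoxy-2,3-dihydro-1-benzofuran-3-carboxylic acid | COc1cc(C[C@H]2C(=O)OC[C@@H]2Cc2cc(OC)c3c(c2)[C@H](C(O)=O)[C@@H](c2ccc(OCc4ccccc4)c(OC)c2)O3)ccc1OCc1ccccc1 | intermediate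
16 | (3R,4R)-3-[4-(benzyloxy)-3-methoxybenzyl]-4-{[(2S,3R)-2-[4-(benzyloxy)-3-methoxyphenyl]-3-(hydroxymethyl)-7-methoxy-2,3-dihydro-1-benzofuran-5-yl]methyl}oxolan-2-one | COc1cc(C[C@H]2C(=O)OC[C@@H]2Cc2cc(OC)c3c(c2)[C@H](CO)[C@@H](c2ccc(OCc4ccccc4)c(OC)c2)O3)ccc1OCc1ccccc1 | intermediate
17 | lappaol A, (3R,4R)-lactone, (2S,3R)-dihydrobenzofuran | COc1cc(C[C@H]2C(=O)OC[C@@H]2Cc2cc(OC)c3c(c2)[C@H](CO)[C@@H](c2ccc(O)c(OC)c2)O3)ccc1O | target

## Step count and risks
Total steps: 10. Longest linear sequence: 9 (3 → 17, steps 2–10).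

**Step 6 (relay double insertion).**
- Risk: either catalyst may touch the "wrong" diazo group, or a carbene may couple with a diazo group. Either would erode yield and the C2 selectivity.
- Mitigating point: two independent enantioselective events meet in one molecule, so stereo-errors appear mainly as diastereomers. These can be removed at the crystalline acid 13.
- Fallback: never let one molecule carry two diazo groups.
  - Set out from 5. Acylation with bromoacetyl bromide gives the iodoaryl bromoacetate F2.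
  - Ditosylhydrazine/DBU turns it into the iodoaryl diazoacetate F3.
  - Rh2(4R-MPPIM)4 in refluxing CH2Cl2 closes the (R)-iodoaryl lactone F4.
  - The Pd/Ag coupling with ethyl diazoacetate is then run on that iodide.
  - The route is rejoined at 9, now isolated, which Rh2(R-PTTL)4 alone closes to 10. This is one step longer.

**Step 4 (Pd coupling of a hindered, electron-rich ortho-alkoxy aryl iodide with ethyl diazoacetate).**
- Risk: slow oxidative addition and loss of the diazo group.
- Fallback: make the C–C bond first and the diazo group afterwards.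
  - From 5, Negishi-type coupling with the Reformatsky reagent BrZnCH2CO2Et gives the aryl acetic ester F1. Conditions are Pd(dba)2/XPhos, THF, rt, with excess reagent to cover the free OH.
  - Regitz diazo transfer (p-ABSA, DBU, MeCN) rejoins the route at 6. This is one step longer.

**Step 8 (alkylation of the carboxylate/enolate dianion).**
- Risk: poor solubility of the dilithio species, carboxylate O-alkylation, or incomplete enolisation.
- Fallback: reduce first and mask the alcohol.
  - From 13, BH3·THF gives the hydroxymethyl lactone F5.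
  - TBSCl/imidazole gives the silyl ether lactone F6.
  - LiHMDS followed by 2 gives the trans-alkylated silyl ether F7.
  - TBAF/AcOH rejoins the route at 16. Step 9 drops out and the route is two steps longer.

## Further compounds
F1 | step 4 | ethyl 2-{2-[(4-benzyloxy-3-methoxybenzyl)oxy]-5-(3-hydroxypropyl)-3-methoxyphenyl}acetate | CCOC(=O)Cc1cc(CCCO)cc(OC)c1OCc1ccc(OCc2ccccc2)c(OC)c1
F2 | step 6 | 3-{4-[(4-benzyloxy-3-methoxybenzyl)oxy]-3-iodo-5-methoxyphenyl}propyl 2-bromoacetate | COc1cc(CCCOC(=O)CBr)cc(I)c1OCc1ccc(OCc2ccccc2)c(OC)c1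
F3 | step 6 | 3-{4-[(4-benzyloxy-3-methoxybenzyl)oxy]-3-iodo-5-methoxyphenyl}propyl 2-diazoacetate | COc1cc(CCCOC(=O)C=[N+]=[N-])cc(I)c1OCc1ccc(OCc2ccccc2)c(OC)c1
F4 | step 6 | (4R)-4-{4-[(4-benzyloxy-3-methoxybenzyl)oxy]-3-iodo-5-methoxybenzyl}oxolan-2-one | COc1cc(C[C@H]2COC(=O)C2)cc(I)c1OCc1ccc(OCc2ccccc2)c(OC)c1
F5 | step 8 | (4R)-4-{[(2S,3R)-2-[4-(benzyloxy)-3-methoxyphenyl]-3-(hydroxymethyl)-7-methoxy-2,3-dihydro-1-benzofuran-5-yl]methyl}oxolan-2-one | O=C1C[C@@H](Cc2cc(OC)c3c(c2)[C@H](CO)[C@@H](c2ccc(OCc4ccccc4)c(OC)c2)O3)CO1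
F6 | step 8 | tert-butyldimethylsilyl ether of F5 | O=C1C[C@@H](Cc2cc(OC)c3c(c2)[C@H](CO[Si](C)(C)C(C)(C)C)[C@@H](c2ccc(OCc4ccccc4)c(OC)c2)O3)CO1
F7 | step 8 | tert-butyldimethylsilyl ether of 16 | COc1cc(C[C@H]2C(=O)OC[C@@H]2Cc2cc(OC)c3c(c2)[C@H](CO[Si](C)(C)C(C)(C)C)[C@@H](c2ccc(OCc4ccccc4)c(OC)c2)O3)ccc1OCc1ccccc1
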